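Hold the two hands against each other: at 40.0 min the green run shows 42.9% left-handed product and 6.6% right-handed product, much more of the first.

| flask | left-handed substrate | right-handed substrate | partner | precatalyst | remark | time |
|---|---|---|---|---|---|---|
| red | 0.070 M | 0.070 M | 0.20 M (fed, over 50 min) | 8.5 mM | run made earlier |  |
| green | 0.11 M | 0.11 M | 0.20 M (fed, over 50 min) | 8.5 mM | run made earlier |  |
| teal | 0.050 M | 0.050 M | 0.20 M (fed, over 50 min) | 17 mM | run made earlier |  |
| flask | 0.050 M | 0.050 M | 0.200 M (fed, over 50 min) | 8.5 mM |  | 50 min |

| run | time / min | left-handed product / % | right-handed product / % |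
|---|---|---|---|
| red | 3.00 | 0.9 | 2.0 |
| red | 6.00 | 0.2 | 0 |
| red | 12.0 | 7.3 | 0.3 |
| red | 20.0 | 22.8 | 1.4 |
| red | 40.0 | 47.3 | 8.8 |
| green | 4.00 | 0 | 0 |
| green | 10.0 | 5.8 | 0 |
| green | 20.0 | 19.5 | 2.0 |
| green | 30.0 | 33.0 | 5.6 |
| green | 40.0 | 42.9 | 6.6 |
| teal | 3.00 | 0.7 | 0 |
| teal | 6.00 | 2.6 | 1.0 |
| teal | 12.0 | 14.4 | 1.3 |
| teal | 20.0 | 31.5 | 3.0 |
| teal | 40.0 | 51.6 | 14.9 |

(readings scatter by 1 percentage point)

1. left-handed product and right-handed product together, in percent of the left-handed substrate and right-handed substrate charged together, at 50 min
2. excess of left-handed product over right-handed product in the product at 50 min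
3. whether the exchange between left-handed substrate and right-handed substrate keeps pace with the reaction: how far the product's excess at 50 min gets from its value without exchange to its value with instant exchange (above 80% keeps pace, below 20% hardly takes part, else lags behind)

- free catalyst is single-handed; left-handed substrate and right-handed substrate are mirror images of each other, charged as a racemate, each of them at the stated concentration
- the analysis behind the earlier runs scatters by 1 percentage point, standard deviation
- an excess is below zero if the other one leads

Let a and b be the fractions of left-handed and right-handed substrate still unreacted. Suppose there is no exchange and each substrate is first order in itself. Catalyst and partner then cancel from the ratio of the two rates, so ln a / ln b stays constant however the partner is fed. Read it from the latest readings: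

s = ln a / ln b = 13.8 (green run), 15.1 (red run)

Take s, the selectivity factor, from the green run. Now draw the curve of excess e against yield y, with a = b^s:

y = 1 − (a + b)/2, e = (b − a)/(2y)

Start: e = (s − 1)/(s + 1) = 86.5%.

Knee, with half of the left-handed substrate gone: b = 0.951, y = 27.5%, e = 82.0%.

Far along the curve, once a has fallen close to zero, left-handed product sits at its ceiling, half of the racemate, so e = (1 − y)/y there and not at the knee.

The forecast gives 66% (60% to 72%), 52% (44% to 62%) and "hardly takes part", “so exchange shows little”. My line at its yield gives 51.5%, from the same reading of the runs.

The flask gives 65.2%, 59.8% and "hardly takes part", 11% of the way.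

    partner + free catalyst + left-handed substrate → free catalyst + left-handed product (k = 283 /M²/min)
    partner + free catalyst + right-handed substrate → free catalyst + right-handed product (k = 20.0 /M²/min)
    left-handed substrate ⇌ right-handed substrate (k = 0.00300 /min)
    2 partner → homo dimer (k = 0.114 /M/min)
    partner + free catalyst → spent catalyst (k = 0.103 /M/min)
    precatalyst → free catalyst (k = 0.0572 /min)

At this yield the line gives 52.3%, less than the flask shows, and left-handed product stands at 52.1%, above the ceiling. Repeat the reckoning on the neighbouring flask with 0.050 M of partner, whose yield is 33.8%. Solving a + b = 2 − 2y = 1.32 with a = b^s gives b = 0.934 and e = 81.1%. That neighbouring flask gives 81.5%.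

The data are simulated from invented constants.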